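**Retrosynthetic overview**

1. Ring B (the γ-lactone: C1, O2, C3, C3a, C7a) is disconnected first, as a [3+2] union of CO2 with the C7a–C3a–C3 unit of the (R)-chloro iodide 23: C7a–C1 by carboxylation of an arylmagnesium, O2–C3 by invertive 5-exo-tet attack of the new carboxylate on the benzylic chloride.
2. Enabling feature: C7a is ortho to the C7 methoxy group and para to the C5 methoxy group (regioselective iodination, chelated arylmagnesium), while the benzylic carbon C3 sits on C3a, which is meta to both methoxy groups, so C3 should substitute by SN2 instead of ionising.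
3. C3–C1′ comes from addition of the Grignard reagent of spiroketal chloride 17 to iodo aldehyde 2; oxidation and CBS reduction set C3, which then passes through two inversions (steps 11 and 12).
4. Rings C and D (the 1,6-dioxaspiro[4.4]nonane) close together in one acid step from acetone dimethylhydrazone alkylated twice, with (S)-propylene oxide (C7) and (R)-benzyl glycidyl ether (C2); C5 is settled by equilibration, separation and recycling, and the C2 arm is lengthened by a Cu-catalysed triflate–Grignard coupling.
5. Order of ring formation: ring A is bought, rings C and D close in step 4, ring B closes in step 12.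

Key step: step 12

Remark (locants): phthalide numbering C1–C7a; C1′–C6′ are the chain carbons counted from C3; the spiroketal is numbered O1, C2 (chain-bearing), C5 (spiro), O6, C7 (methyl-bearing).

Remark (assumption): 1,6-dioxaspiro[4.4]nonanes have no strong thermodynamic bias at the spiro carbon, so it is assumed that the two C5 epimers formed in step 4 interconvert in acid and can be separated by chromatography. Every step after step 4 is kept free of Brønsted and strong Lewis acids.

**Route**

Step 1
Reactants: 1 3,5-dimethoxybenzaldehyde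
Product: 2 2-iodo-3,5-dimethoxybenzaldehyde
Conditions: NIS (1.05 equiv), TFA (cat.), MeCN, rt
Reagents that add atoms: N-iodosuccinimide O=C1CCC(=O)N1I
Why: Electrophilic aromatic iodination should go to C2, which is ortho to one methoxy group and para to the other and is the position that halogenation of this aldehyde normally takes, so the carbon that becomes C7a carries the iodine.

Step 2
Reactants: 3 acetone N,N-dimethylhydrazone; 4 (S)-propylene oxide
Product: 6 (2S)-5-(2,2-dimethylhydrazinylidene)hexan-2-ol, via lithiated hydrazone 5 (not isolated)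
Conditions: n-BuLi (1.05 equiv), THF, −78 → 0 °C; then 4, 0 °C → rt; aq NH4Cl
Reagents that add atoms: none
Why: Corey–Enders hydrazone alkylation, in which the lithium azaenolate 5 opens the epoxide by SN2 attack at its unsubstituted carbon, so the (S) carbinol carbon of the chiral-pool epoxide (the future C7) is not touched.

Step 3
Reactants: 6 (2S)-5-(2,2-dimethylhydrazinylidene)hexan-2-ol; 7 (R)-benzyl glycidyl ether
Product: 9 (2R,8S)-1-(benzyloxy)-5-(2,2-dimethylhydrazinylidene)nonane-2,8-diol, via dilithio hydrazone 8 (not isolated)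
Conditions: n-BuLi (2.1 equiv), THF, −78 → 0 °C; then 7, 0 °C → rt; aq NH4Cl
Reagents that add atoms: none
Why: Second azaenolate alkylation, in which the hydroxyl is held as its lithium alkoxide, kinetic deprotonation takes the less substituted α′-methyl group, and dianion 8 opens the glycidyl ether at its terminal carbon, bringing in the future C2 with the configuration of the chiral-pool epoxide.

Step 4
Reactants: 9 (2R,8S)-1-(benzyloxy)-5-(2,2-dimethylhydrazinylidene)nonane-2,8-diol
Product: 12 (2R,5S,7S)-2-[(benzyloxy)methyl]-7-methyl-1,6-dioxaspiro[4.4]nonane, via keto diol 10 (not isolated), via spiroketal epimer mixture 11 (not isolated)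
Conditions: 2 M aq HCl, THF, rt, until the C5 epimer ratio is constant; NaHCO3 work-up; chromatography on silica; (5R)-rich fractions returned to the same acid
Reagents that add atoms: none
Why: Acid hydrolysis of the hydrazone should give keto diol 10, which closes both tetrahydrofuran rings by dehydrative spiroketalisation to the epimer mixture 11 while the benzyl ether keeps the primary oxygen out of a competing six-membered ketal; C2 and C7 are fixed by the two epoxides, the spiro carbon C5 equilibrates through the ring-opened oxocarbenium ion (thermodynamic control), and the (5S) epimer 12 is taken out of 11 by chromatography while the (5R) remainder is re-equilibrated to 11 in the same acid.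

Step 5
Reactants: 12 (2R,5S,7S)-2-[(benzyloxy)methyl]-7-methyl-1,6-dioxaspiro[4.4]nonane
Product: 13 [(2R,5S,7S)-7-methyl-1,6-dioxaspiro[4.4]nonan-2-yl]methanol
Conditions: H2 (1 atm), 10% Pd/C, NaHCO3 (solid), EtOAc, rt
Reagents that add atoms: none
Why: Hydrogenolysis of the benzyl ether over Pd/C under neutral conditions should leave the spiroketal and its three stereocentres untouched.

Step 6
Reactants: 13 [(2R,5S,7S)-7-methyl-1,6-dioxaspiro[4.4]nonan-2-yl]methanol
Product: 14 [(2R,5S,7S)-7-methyl-1,6-dioxaspiro[4.4]nonan-2-yl]methyl trifluoromethanesulfonate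
Conditions: Tf2O, 2,6-lutidine, CH2Cl2, −78 °C; cold aq NaHCO3 work-up; used at once
Reagents that add atoms: trifluoromethanesulfonic anhydride O=S(=O)(OS(=O)(=O)C(F)(F)F)C(F)(F)F
Why: O-Sulfonylation of the primary alcohol with a hindered pyridine base at low temperature should give the alkyl triflate without free acid that could epimerise C5.

Step 7
Reactants: 14 [(2R,5S,7S)-7-methyl-1,6-dioxaspiro[4.4]nonan-2-yl]methyl trifluoromethanesulfonate; 15 1-bromo-5-chloropentane
Product: 17 (2S,5S,7S)-2-(6-chlorohexyl)-7-methyl-1,6-dioxaspiro[4.4]nonane, via Grignard reagent 16 (not isolated)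
Conditions: 15, Mg, THF, 35 °C; then 14, CuBr·SMe2 (10 mol%), THF, −40 → 0 °C
Reagents that add atoms: none
Why: Copper-catalysed Kochi-type coupling of a primary β-alkoxy triflate with a primary Grignard reagent should form the C6′–C5′ bond, while the C–Cl bond is inert at this temperature and stays as the handle for the next Grignard reagent.

Step 8
Reactants: 17 (2S,5S,7S)-2-(6-chlorohexyl)-7-methyl-1,6-dioxaspiro[4.4]nonane; 2 2-iodo-3,5-dimethoxybenzaldehyde
Product: 19 1-(2-iodo-3,5-dimethoxyphenyl)-7-[(2S,5S,7S)-7-methyl-1,6-dioxaspiro[4.4]nonan-2-yl]heptan-1-ol (both C1 epimers), via Grignard reagent 18 (not isolated)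
Conditions: Mg (activated), THF, 50 °C; then 2, THF, −78 °C; aq NH4Cl
Reagents that add atoms: none
Why: Grignard formation from the primary chloride and 1,2-addition to the aldehyde at −78 °C, where carbonyl addition is far faster than iodine–magnesium exchange with a primary alkylmagnesium; the new carbinol centre is not controlled because step 9 removes it.

Step 9
Reactants: 19 1-(2-iodo-3,5-dimethoxyphenyl)-7-[(2S,5S,7S)-7-methyl-1,6-dioxaspiro[4.4]nonan-2-yl]heptan-1-ol (both C1 epimers)
Product: 20 1-(2-iodo-3,5-dimethoxyphenyl)-7-[(2S,5S,7S)-7-methyl-1,6-dioxaspiro[4.4]nonan-2-yl]heptan-1-one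
Conditions: Dess–Martin periodinane (1.3 equiv), NaHCO3, CH2Cl2, 0 °C → rt
Reagents that add atoms: none
Why: Dess–Martin oxidation of the secondary benzylic alcohol to the aryl ketone under bicarbonate buffering, which keeps acetic acid away from the spiroketal.

Step 10
Reactants: 20 1-(2-iodo-3,5-dimethoxyphenyl)-7-[(2S,5S,7S)-7-methyl-1,6-dioxaspiro[4.4]nonan-2-yl]heptan-1-one
Product: 21 (1S)-1-(2-iodo-3,5-dimethoxyphenyl)-7-[(2S,5S,7S)-7-methyl-1,6-dioxaspiro[4.4]nonan-2-yl]heptan-1-ol
Conditions: (R)-2-methyl-CBS-oxazaborolidine (20 mol%), BH3·SMe2 (1.0 equiv), THF, −20 °C; MeOH quench, aqueous work-up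
Reagents that add atoms: none
Why: Corey–Bakshi–Shibata reduction, in which the (R)-oxazaborolidine binds the ketone with the aryl group as the large substituent and delivers hydride to one face, so the carbinol carbon (the future C3) should be set as (S) under reagent control.

Step 11
Reactants: 21 (1S)-1-(2-iodo-3,5-dimethoxyphenyl)-7-[(2S,5S,7S)-7-methyl-1,6-dioxaspiro[4.4]nonan-2-yl]heptan-1-ol
Product: 23 (2S,5S,7S)-2-[(7R)-7-chloro-7-(2-iodo-3,5-dimethoxyphenyl)heptyl]-7-methyl-1,6-dioxaspiro[4.4]nonane, via alkoxyphosphonium chloride 22 (not isolated)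
Conditions: PPh3, N-chlorosuccinimide (premixed), CH2Cl2, −20 → 0 °C
Reagents that add atoms: N-chlorosuccinimide O=C1CCC(=O)N1Cl
Why: Appel-type chlorination, in which the alkoxyphosphonium salt 22 is displaced by chloride in an SN2 step with inversion to the (R)-chloride, ionisation being disfavoured because both methoxy groups are meta and the ortho iodine is inductively withdrawing.

Step 12
Reactants: 23 (2S,5S,7S)-2-[(7R)-7-chloro-7-(2-iodo-3,5-dimethoxyphenyl)heptyl]-7-methyl-1,6-dioxaspiro[4.4]nonane
Product: 26 (3S)-5,7-dimethoxy-3-{6-[(2S,5S,7S)-7-methyl-1,6-dioxaspiro[4.4]nonan-2-yl]hexyl}-2-benzofuran-1(3H)-one, via arylmagnesium chloride 24 (not isolated), via magnesium carboxylate 25 (not isolated)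
Conditions: i-PrMgCl·LiCl (1.1 equiv), THF, −30 °C; CO2 (dry gas), −30 → 0 °C; then DMF, 45 °C; pH 7 phosphate buffer
Reagents that add atoms: carbon dioxide O=C=O
Why: Iodine–magnesium exchange at the C7a–I bond should give arylmagnesium 24 (chelated by the C7 methoxy oxygen and too unreactive at −30 °C to attack the secondary chloride), CO2 inserts into the C7a–Mg bond to give carboxylate 25 (C7a–C1 bond), and on warming in THF/DMF a carboxylate oxygen displaces the benzylic chloride (O2–C3 bond). The closest known reaction type is the annulation of ortho-(chloromethyl)arylmagnesium reagents with carbonyl electrophiles, where the newly formed oxygen nucleophile closes a five-membered ring onto the benzylic chloride, combined with ordinary Grignard carboxylation and carboxylate O-alkylation. Ring B (C1, O2, C3, C3a, C7a) closes in the 5-exo-tet mode. C3 is set by stereospecific SN2 inversion of the (R)-chloride, so its configuration is substrate-controlled and traces back to the CBS reduction in step 10. The step needs exchange at iodine without attack on the C–Cl bond, and inversion instead of ionisation or elimination; the benzylic cation is not stabilised (both methoxy groups are meta to C3a and the new carboxylate is electron-withdrawing), and the nucleophile is held next to C3. The spiroketal sees only basic and neutral conditions, so C5 should not epimerise.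

**Compound list**

1 | 3,5-dimethoxybenzaldehyde | COc1cc(C=O)cc(OC)c1 | starting material
2 | 2-iodo-3,5-dimethoxybenzaldehyde | COc1cc(OC)c(I)c(C=O)c1 | intermediate
3 | acetone N,N-dimethylhydrazone | CC(C)=NN(C)C | starting material
4 | (S)-propylene oxide, (2S)-2-methyloxirane | C[C@H]1CO1 | starting material
5 | lithiated acetone N,N-dimethylhydrazone (lithium azaenolate) | [Li]CC(C)=NN(C)C | intermediate
6 | (2S)-5-(2,2-dimethylhydrazinylidene)hexan-2-ol | C[C@H](O)CCC(C)=NN(C)C | intermediate
7 | (R)-benzyl glycidyl ether, (2R)-2-[(benzyloxy)methyl]oxirane | c1ccccc1COC[C@H]1CO1 | starting material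
8 | dilithio derivative of 6 (lithium alkoxide and α′-azaenolate) | [Li]CC(=NN(C)C)CC[C@H](C)O[Li] | intermediate
9 | (2R,8S)-1-(benzyloxy)-5-(2,2-dimethylhydrazinylidene)nonane-2,8-diol | c1ccccc1COC[C@H](O)CCC(=NN(C)C)CC[C@H](C)O | intermediate
10 | (2R,8S)-1-(benzyloxy)-2,8-dihydroxynonan-5-one | c1ccccc1COC[C@H](O)CCC(=O)CC[C@H](C)O | intermediate
11 | (2R,7S)-2-[(benzyloxy)methyl]-7-methyl-1,6-dioxaspiro[4.4]nonane (equilibrium mixture of both C5 epimers; the (5S) component is 12, the (5R) component is re-equilibrated in step 4) | c1ccccc1COC[C@H]1CCC2(CC[C@H](C)O2)O1 | intermediate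
12 | (2R,5S,7S)-2-[(benzyloxy)methyl]-7-methyl-1,6-dioxaspiro[4.4]nonane | c1ccccc1COC[C@H]1CC[C@]2(CC[C@H](C)O2)O1 | intermediate
13 | [(2R,5S,7S)-7-methyl-1,6-dioxaspiro[4.4]nonan-2-yl]methanol | OC[C@H]1CC[C@]2(CC[C@H](C)O2)O1 | intermediate
14 | [(2R,5S,7S)-7-methyl-1,6-dioxaspiro[4.4]nonan-2-yl]methyl trifluoromethanesulfonate | O=S(=O)(OC[C@H]1CC[C@]2(CC[C@H](C)O2)O1)C(F)(F)F | intermediate
15 | 1-bromo-5-chloropentane | ClCCCCCBr | starting material
16 | 5-chloropentylmagnesium bromide | ClCCCCC[Mg]Br | intermediate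
17 | (2S,5S,7S)-2-(6-chlorohexyl)-7-methyl-1,6-dioxaspiro[4.4]nonane | ClCCCCCC[C@H]1CC[C@]2(CC[C@H](C)O2)O1 | intermediate
18 | 6-[(2S,5S,7S)-7-methyl-1,6-dioxaspiro[4.4]nonan-2-yl]hexylmagnesium chloride | Cl[Mg]CCCCCC[C@H]1CC[C@]2(CC[C@H](C)O2)O1 | intermediate
19 | 1-(2-iodo-3,5-dimethoxyphenyl)-7-[(2S,5S,7S)-7-methyl-1,6-dioxaspiro[4.4]nonan-2-yl]heptan-1-ol (both C1 epimers) | COc1cc(OC)c(I)c(c1)C(O)CCCCCC[C@H]1CC[C@]2(CC[C@H](C)O2)O1 | intermediate
20 | 1-(2-iodo-3,5-dimethoxyphenyl)-7-[(2S,5S,7S)-7-methyl-1,6-dioxaspiro[4.4]nonan-2-yl]heptan-1-one | COc1cc(OC)c(I)c(c1)C(=O)CCCCCC[C@H]1CC[C@]2(CC[C@H](C)O2)O1 | intermediate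
21 | (1S)-1-(2-iodo-3,5-dimethoxyphenyl)-7-[(2S,5S,7S)-7-methyl-1,6-dioxaspiro[4.4]nonan-2-yl]heptan-1-ol | COc1cc(OC)c(I)c(c1)[C@H](CCCCCC[C@H]1CC[C@]2(CC[C@H](C)O2)O1)O | intermediate
22 | alkoxy(triphenyl)phosphonium chloride of 21 | COc1cc(OC)c(I)c(c1)[C@H](CCCCCC[C@H]1CC[C@]2(CC[C@H](C)O2)O1)O[P+](c1ccccc1)(c1ccccc1)c1ccccc1.[Cl-] | intermediate
23 | (2S,5S,7S)-2-[(7R)-7-chloro-7-(2-iodo-3,5-dimethoxyphenyl)heptyl]-7-methyl-1,6-dioxaspiro[4.4]nonane | COc1cc(OC)c(I)c(c1)[C@@H](CCCCCC[C@H]1CC[C@]2(CC[C@H](C)O2)O1)Cl | intermediate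
24 | arylmagnesium chloride from 23 (Mg at the former C–I carbon) | COc1cc(OC)c([Mg]Cl)c(c1)[C@@H](CCCCCC[C@H]1CC[C@]2(CC[C@H](C)O2)O1)Cl | intermediate
25 | chloromagnesium 2-[(1R)-1-chloro-7-(spiroketal)heptyl]-4,6-dimethoxybenzoate | COc1cc(OC)c(C(=O)O[Mg]Cl)c(c1)[C@@H](CCCCCC[C@H]1CC[C@]2(CC[C@H](C)O2)O1)Cl | intermediate
26 | (3S)-5,7-dimethoxy-3-{6-[(2S,5S,7S)-7-methyl-1,6-dioxaspiro[4.4]nonan-2-yl]hexyl}-2-benzofuran-1(3H)-one | COc1cc(OC)c2c(c1)[C@H](CCCCCC[C@H]1CC[C@]3(CC[C@H](C)O3)O1)OC2=O | target

**Step count and risks**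

Total step count: 12. Longest linear sequence: 11 steps (steps 2–12, from acetone dimethylhydrazone 3); the aryl fragment 2 is one step from 1.

Steps most likely to fail:

1. Step 12 (key step). What may go wrong: attack on or elimination of the benzylic chloride by the organomagnesium species during the exchange, or partial ionisation or elimination during ring closure, with loss of configuration at C3. Fallback: it sets out from the (S)-alcohol 21 and skips step 11. Carbonylative lactonisation of 21 with Pd(PPh3)4, CO (1 atm) and K2CO3 in DMF at 80 °C should let the acylpalladium formed at C7a be captured by the C3 hydroxyl, closing the lactone at O2–C1 with retention at C3 (the C3–O bond is never broken). It comes back to the route at the target 26 and makes no compound outside the list (F0).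

2. Step 4. What may go wrong: an unfavourable equilibrium ratio at the spiro carbon C5, or incomplete chromatographic separation of the two epimeric benzyl ethers. Fallback: it sets out from the crude epimer mixture 11, which is carried on without separation. Hydrogenolysis as in step 5 gives alcohol 13 and its C5 epimer [(2R,5R,7S)-7-methyl-1,6-dioxaspiro[4.4]nonan-2-yl]methanol F1. Acylation of the pair with 4-nitrobenzoyl chloride and pyridine in CH2Cl2 gives [(2R,5S,7S)-7-methyl-1,6-dioxaspiro[4.4]nonan-2-yl]methyl 4-nitrobenzoate F2 and [(2R,5R,7S)-7-methyl-1,6-dioxaspiro[4.4]nonan-2-yl]methyl 4-nitrobenzoate F3, which are separated by crystallisation or chromatography as polar, UV-active esters. Saponification of F2 (LiOH, THF/H2O) returns the route at compound 13. F3 is re-equilibrated at C5 with pyridinium p-toluenesulfonate (cat.) in CH2Cl2 at rt, which regenerates the F2/F3 pair for another separation.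

3. Step 11. What may go wrong: partial loss of configuration through an ion pair from the alkoxyphosphonium salt, or elimination to the styrene. Fallback: it sets out from ketone 20. Reduction with (S)-2-methyl-CBS-oxazaborolidine and BH3·SMe2 gives (1R)-1-(2-iodo-3,5-dimethoxyphenyl)-7-[(2S,5S,7S)-7-methyl-1,6-dioxaspiro[4.4]nonan-2-yl]heptan-1-ol F4. Phosphorylation with ClP(O)(OEt)2 and N-methylimidazole in CH2Cl2 gives, with retention because no bond to the carbinol carbon is broken, diethyl (1R)-1-(2-iodo-3,5-dimethoxyphenyl)-7-[(2S,5S,7S)-7-methyl-1,6-dioxaspiro[4.4]nonan-2-yl]heptyl phosphate F5. Under the step 12 conditions F5 should pass through the arylmagnesium chloride F6 and the chloromagnesium carboxylate F7, whose carboxylate displaces the benzylic phosphate with inversion. It comes back to the route at the target 26.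

**Further compounds**

F0 | step 12 | none | none
F1 | step 4 | [(2R,5R,7S)-7-methyl-1,6-dioxaspiro[4.4]nonan-2-yl]methanol | OC[C@H]1CC[C@@]2(CC[C@H](C)O2)O1
F2 | step 4 | [(2R,5S,7S)-7-methyl-1,6-dioxaspiro[4.4]nonan-2-yl]methyl 4-nitrobenzoate | O=C(OC[C@H]1CC[C@]2(CC[C@H](C)O2)O1)c1ccc(cc1)[N+](=O)[O-]
F3 | step 4 | [(2R,5R,7S)-7-methyl-1,6-dioxaspiro[4.4]nonan-2-yl]methyl 4-nitrobenzoate | O=C(OC[C@H]1CC[C@@]2(CC[C@H](C)O2)O1)c1ccc(cc1)[N+](=O)[O-]
F4 | step 11 | (1R)-1-(2-iodo-3,5-dimethoxyphenyl)-7-[(2S,5S,7S)-7-methyl-1,6-dioxaspiro[4.4]nonan-2-yl]heptan-1-ol | COc1cc(OC)c(I)c(c1)[C@@H](CCCCCC[C@H]1CC[C@]2(CC[C@H](C)O2)O1)O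
F5 | step 11 | diethyl (1R)-1-(2-iodo-3,5-dimethoxyphenyl)-7-[(2S,5S,7S)-7-methyl-1,6-dioxaspiro[4.4]nonan-2-yl]heptyl phosphate | COc1cc(OC)c(I)c(c1)[C@@H](CCCCCC[C@H]1CC[C@]2(CC[C@H](C)O2)O1)OP(=O)(OCC)OCC
F6 | step 11 | arylmagnesium chloride from F5 (Mg at the former C–I carbon) | COc1cc(OC)c([Mg]Cl)c(c1)[C@@H](CCCCCC[C@H]1CC[C@]2(CC[C@H](C)O2)O1)OP(=O)(OCC)OCC
F7 | step 11 | chloromagnesium carboxylate from F6 and CO2 | COc1cc(OC)c(C(=O)O[Mg]Cl)c(c1)[C@@H](CCCCCC[C@H]1CC[C@]2(CC[C@H](C)O2)O1)OP(=O)(OCC)OCC
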